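The constants were set for the occasion; the flask was simulated.

Freeze the partner.

    target + catalyst ⇌ isomer of the product + catalyst, rate k1*[catalyst]*[target] forward; the back reaction follows from the equilibrium constant (K1 = 1.26, k1 = 242 M⁻¹ min⁻¹, Ea1 = 45.0 kJ mol⁻¹, ΔH1 = 0 kJ mol⁻¹)
    starting material + partner + catalyst ⇌ target + catalyst, rate k2*[starting material]*[partner]*[catalyst] forward; the back reaction follows from the equilibrium constant (K2 = 0.048 M⁻¹, k2 = 29.5 M⁻² min⁻¹, Ea2 = 35.0 kJ mol⁻¹, ΔH2 = −34.0 kJ mol⁻¹)
    (constants at 25 °C)

| setting | south | south-east | north-west | south-west |
|---|---|---|---|---|
| starting material | 0.52 M | 0.52 M | 0.52 M | 0.52 M |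
| partner | 2.60 M | 2.60 M | 2.60 M | 2.60 M |
| catalyst | 0.26 mM | 0.26 mM | 0.26 mM | 0.26 mM |
| temperature | 25 °C |  | 50 °C | 0 °C |
| time | 3.0 h | 3.0 h | 3.0 h | 3.0 h |
| remark |  | at 50 °C until 2.0 h, from then on at 0 °C |  |  |

* the flask that comes out highest in amount of target, in percent of the starting material charged, or "all alike" when all lie within 1.5 percentage points (south / south-east / north-west / south-west / all alike)
* target at the end, in percent of the starting material charged, south
* target at the end, in percent of the starting material charged, south-east
* target at the end, in percent of the starting material charged, north-west
* target at the end, in percent of the starting material charged, south-west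

- the list of constants is for 25 °C, to be carried to other temperatures by the activation energies and enthalpies

The partner is charged at 5.00 times the starting material, so I hold c(partner) at its charge, a pseudo-first-order view of the coupling. That folds the flask into one number: X, the equilibrium constant of the coupling times c(partner), which is the ratio of target to starting material at rest. The isomerisation has enthalpy 0 kJ mol⁻¹, so its equilibrium ratio of isomer to target, which holds at rest and not on the way there, is 1.26 at each of these temperatures. The resting share of target is then X over one plus X plus 1.26 X. X is 0.125 in south, 0.0432 in north-west and 0.438 in south-west. The shares are 9.73%, 3.94% and, for the cold, 22.0%, the cold resting share.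

Is one number enough? X holds no time. The coupling's clock, one over its forward and back rates added, is 5.56 min in south, far shorter than the run, so south may rest. In the cold I slow the rate constant by the square root of 11 and get a clock of 50.3 min. With that clock I reckon south-west at 21.4% at the end. I start south-east from 3.94% after its hot part; it has 60.0 min of cold, which is near one clock, so I reckon it at 16.5%. My order puts south-west first.

The forecast also names south-west, with 9.4% for south, 16.3% for south-east, 3.9% for north-west and 19.4% for south-west. Its south-west figure is lower than mine, and it puts the cold equilibrium at about 21, where I have 22.0%. Its ground for south-east is that the flask “has only its last hour cold to climb”.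

South-west comes out highest at 19.4%, with south-east at 16.2%, south at 9.41% and north-west at 3.87%, and each lies inside the forecast's range. My south-west figure stands 2 percentage points too high. After 30.0 h, south-west and south-east both read 20.9%. With the partner unfrozen to the 90.5% of its charge left then, the cold resting share 22.0% becomes 20.9%.

The neighbour is south-west read at 50 min, close to one cold clock: 22.0% and that clock give 13.9% of target. The run gives 14.1%, beside 4.42% of isomer.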